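The trap at this bench was reading target as the part reacted: in the east run at 50.0 h, solid substrate read 0% and target 41%. That gap of 59.0% lay close to the protic impurity charged there, 60.0% of the solid substrate.

| flask | solid substrate | acid | protic impurity | remark | time |
|---|---|---|---|---|---|
| east | 7 mM | 1.4 mM | 4.2 mM | run made earlier |  |
| north | 28 mM | 1.4 mM | 4.2 mM | run made earlier |  |
| flask | 14 mM | 1.40 mM | 4.20 mM |  | 40 h |

| run | time / h | solid substrate / % | target / % |
|---|---|---|---|
| east | 3.00 | 68 | 4 |
| east | 10.0 | 0 | 18 |
| east | 15.0 | 2 | 28 |
| east | 25.0 | 1 | 34 |
| east | 40.0 | 0 | 37 |
| east | 50.0 | 0 | 41 |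
| north | 8.00 | 79 | 6 |
| north | 15.0 | 63 | 8 |
| north | 25.0 | 41 | 21 |
| north | 30.0 | 34 | 27 |
| north | 40.0 | 15 | 40 |
| north | 50.0 | 1 | 57 |

(readings scatter by 1.5 percentage points)

- acid is the free proton; pH is minus the decimal logarithm of its molar concentration
- solid, in amounts per volume of the solution: solid substrate
- the numbers in the tables scatter with a standard deviation of 1.5 percentage points
- at the start none of the solid substrate is in solution
- what has only dissolved of solid substrate counts as not reacted

* part of the solid substrate that has reacted (what has only dissolved counts as not reacted) at 40 h
* pH of the solution at 40 h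

So for the flask I carried 30.0%: protic impurity charged over solid substrate charged, the impurity share, which I took as the part of the charge lost one for one without giving target. Leave the flask stirring when the solid disappears: the east run read 0% solid at 10.0 h with target at 18%, and target kept climbing. I reckoned reacted as target plus share. Target at 40 h read 37% east and 40% north, so my low estimate for the flask was 67.0%. The forecast differed, lower than my estimate: 45% at pH 2.87, on the ground that “Target formation is strongly nonlinear in dissolved substrate.”

    2 starting material → self-condensation product (k = 2.29 M⁻¹ h⁻¹)
    starting material + acid → weak acid + acid + target (k = 39.9 M⁻¹ h⁻¹)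
    starting material + protic impurity → quenched substrate (k = 77.3 M⁻¹ h⁻¹)
    starting material → weak acid + target (k = 0.0229 h⁻¹)
    weak acid ⇌ conjugate base + acid, settled at all times (K = 1.60 × 10⁻⁶ M)
    solid substrate ⇌ starting material, rate k6*(cs6 - [starting material]) while solid is left; crystals form when [starting material] > cs6 (solubility = 14.0 mM, k = 0.0577 h⁻¹)

The flask gave 94.0% at pH 2.85, holding 54.7% target, 30.0% quenched substrate against the share of 30.0%, and 9.32% self-condensation product, with 0.056% of its protic impurity left. The neighbour flask held a quarter of the solid substrate, so its share came to 120%, above the whole charge, and the reckoning capped quenching at the charge. There solid substrate was the limiting reagent, with 0.021% of it left: >99.9% reacted, giving 71.8% quenched substrate, below that cap, and 26.6% target, with 40% of its protic impurity still unbound.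

The readings are simulated for an exercise; noise was put on by code.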